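**Plan**

1. Retrosynthesis: the two isovalerates, the C19 silyl ether and the tert-butyl ester come off first. The side chain is cut at C11–C12 (allylic bromide + acetoacetate dianion; C13 methyl by enol phosphate/cuprate), leaving a C11 ester on a 6-oxygenated decalin.
2. The decalin is cut at C5–C10 and C7–C8 in one operation. Ring B has its only oxygen on C6, flanked by C5 and C7 (the α and α′ carbons of a methyl ketone). Its C8(CH3)=C9–C11 unit is the dehydrated aldol of an alkylidene acetoacetate (C10 β-carbon, C8 acetyl carbon, C11 ester carbon), and C6 and C8 are 1,5-related through C5–C10–C9. A Michael/aldol-condensation [3+3] bicyclisation of the open chain C7…C8 therefore closes ring A and then ring B.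
3. Forward: the chain is joined from methyl acetoacetate (C19, C4, C3, C2), a silyl propargyl bromide (C1, C10, C20), MeI (C18), allyl bromide (C5–C7) and ethyl acetoacetate (C17, C8, C9, C11). Ring A, then ring B close in step 9; C12–C16 are added afterwards.
4. Stereochemistry: C3 from asymmetric hydrogenation; C4 from two chelate-controlled dianion alkylations, each anti to O3; C10 and C5 from the chair transition state of the ring A closure (axial C19 ester cis to the axial C20 methyl; C5 correctable by enolisation); C6 by hydride attack on the α-face, secured as the 19,6β-lactone; the 13E olefin from a Z-enol phosphate and a cuprate.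

Key step: step 9

Remark: labdane numbering (C1–C10 ring carbons, C11–C16 side chain, C17 on C8, C18/C19 on C4, C20 on C10) is used for all intermediates; step 7 is assumed to give the 1-alkenyl isomer 11, its conjugated isomer being equally serviceable because step 9 equilibrates them.

**Route**

Step 1
Reactants: 1 methyl acetoacetate; 2 3-bromo-1-(trimethylsilyl)prop-1-yne
Product: 3 methyl 3-oxo-7-(trimethylsilyl)hept-6-ynoate
Conditions: NaH, THF, 0 °C; n-BuLi, 0 °C; then 2, 0 °C → rt; H2O
Reagents that add atoms: none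
Why: Acetoacetate dianion γ-alkylation, the terminal carbanion being the more nucleophilic site, should join C2 to C1 with the propargylic bromide.

Step 2
Reactants: 3 methyl 3-oxo-7-(trimethylsilyl)hept-6-ynoate
Product: 4 methyl (3R)-3-hydroxy-7-(trimethylsilyl)hept-6-ynoate
Conditions: RuCl2[(R)-BINAP] (0.5 mol%), H2 (10 atm), MeOH, 50 °C
Reagents that add atoms: none
Why: Noyori asymmetric hydrogenation of a β-keto ester with the (R)-BINAP ligand should set the (3R) carbinol (C3 of the target) and leave the silyl-capped alkyne untouched.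

Step 3
Reactants: 4 methyl (3R)-3-hydroxy-7-(trimethylsilyl)hept-6-ynoate
Product: 5 methyl (2R,3R)-3-hydroxy-2-methyl-7-(trimethylsilyl)hept-6-ynoate
Conditions: LiN(i-Pr)2 (2.2 equiv), THF, −78 → −20 °C; MeI, DMPU, −78 → 0 °C; H2O
Reagents that add atoms: iodomethane, CI
Why: Fráter–Seebach alkylation, in which the lithium-chelated alkoxide enolate is methylated on the face anti to the C3 chain, should give the 2,3-anti product.

Step 4
Reactants: 5 methyl (2R,3R)-3-hydroxy-2-methyl-7-(trimethylsilyl)hept-6-ynoate; 6 allyl bromide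
Product: 7 methyl (2R,3R)-3-hydroxy-2-methyl-2-(prop-2-en-1-yl)-7-(trimethylsilyl)hept-6-ynoate
Conditions: LiN(i-Pr)2 (2.3 equiv), THF, −78 → −20 °C; 6, DMPU, −78 → 0 °C; H2O
Reagents that add atoms: none
Why: A second Fráter–Seebach alkylation, the allyl group again entering anti to the carbinol substituent of the chelated dianion, should set quaternary C4 with the allyl group (C5–C7) anti and the methyl (C18) syn to O3, as the target requires.

Step 5
Reactants: 7 methyl (2R,3R)-3-hydroxy-2-methyl-2-(prop-2-en-1-yl)-7-(trimethylsilyl)hept-6-ynoate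
Product: 8 methyl (2R,3R)-3-hydroxy-2-methyl-2-(prop-2-en-1-yl)hept-6-ynoate
Conditions: K2CO3 (cat.), MeOH, rt
Reagents that add atoms: none
Why: Base-catalysed methanolysis of the alkynyl C–Si bond (protodesilylation) should free the terminal alkyne without touching the hindered ester.

Step 6
Reactants: 8 methyl (2R,3R)-3-hydroxy-2-methyl-2-(prop-2-en-1-yl)hept-6-ynoate
Product: 9 methyl (2R,3R)-3-acetoxy-2-methyl-2-(prop-2-en-1-yl)hept-6-ynoate
Conditions: Ac2O, DMAP, pyridine, CH2Cl2, rt → 40 °C
Reagents that add atoms: acetic anhydride, CC(=O)OC(C)=O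
Why: DMAP-catalysed acetylation gives an acid-stable ester that keeps O3 from forming a hemiketal or dihydrofuran with the later C6 ketone and that the later hydride step removes.

Step 7
Reactants: 9 methyl (2R,3R)-3-acetoxy-2-methyl-2-(prop-2-en-1-yl)hept-6-ynoate; 10 ethyl acetoacetate
Product: 11 1-ethyl 8-methyl (6R,7R)-6-acetoxy-2-acetyl-7-methyl-3-methylidene-7-(prop-2-en-1-yl)octanedioate
Conditions: In(OTf)3 (5 mol%), 10 (5 equiv), neat, 100 °C
Reagents that add atoms: none
Why: Indium-catalysed addition of a 1,3-dicarbonyl compound to an unactivated terminal alkyne (intermolecular Conia-ene-type carbometalation by the indium enolate) is Markovnikov, so C9 should bond to the internal alkyne carbon C10 while the allyl alkene is left.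

Step 8
Reactants: 11 1-ethyl 8-methyl (6R,7R)-6-acetoxy-2-acetyl-7-methyl-3-methylidene-7-(prop-2-en-1-yl)octanedioate
Product: 12 1-ethyl 8-methyl (6R,7R)-6-acetoxy-2-acetyl-7-methyl-3-methylidene-7-(2-oxopropyl)octanedioate
Conditions: PdCl2 (10 mol%), CuCl (1 equiv), O2 (1 atm), DMF/H2O (7:1), rt
Reagents that add atoms: water, O
Why: Tsuji–Wacker oxidation should hydroxypalladate the monosubstituted allyl alkene at its internal carbon to give the C6 methyl ketone, the 1,1-disubstituted alkene being much slower.

Step 9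
Reactants: 12 1-ethyl 8-methyl (6R,7R)-6-acetoxy-2-acetyl-7-methyl-3-methylidene-7-(2-oxopropyl)octanedioate
Product: 16 enone diester (11-ethyl 19-methyl 3α-acetoxy-6-oxo-12,13,14,15,16-pentanorlabd-7-ene-11,19-dioate), via alkylidene acetoacetate 13 (not isolated), via Michael adduct 14 (not isolated), via aldol 15 (not isolated)
Conditions: Sc(OTf)3 (10 mol%), TsOH·H2O (30 mol%), toluene, 90 °C, Dean–Stark trap
Reagents that add atoms: none
Why: Acid should move the C10=C20 bond into conjugation (13, all double-bond isomers converging), after which the more substituted enol of the C6 ketone adds through C5 to the chelate-activated β-carbon C10 (ring A, 6-(enolexo)-exo-trig Michael closure to 14) and the C7 methyl of the same ketone condenses with the C8 acetyl carbonyl (ring B, 6-(enolendo)-exo-trig aldol closure to 15, then loss of water). The closest known reaction type is the Michael/aldol-condensation [3+3] cyclohexenone annulation of a ketone with a β,β-disubstituted enone or an alkylidene acetoacetate (isophorone and Hagemann ester formation, acid-catalysed Robinson annulation), here intramolecular so that one ketone serves as the C5/C7 dinucleophile. C10 should be set in a chair transition state with the C20 methyl axial and the bulky C9 dicarbonyl arm equatorial, in which the C19 ester, conformationally smaller than the C18 methyl, takes the axial site syn to C20 and the C3 acetoxy group lies axial. C5 is set trans to C20 in the same chair and stays correctable by enolisation towards the trans-fused 6-ketone, while C8 and C9 need no control (C8 is dehydrated, C9 epimerises and becomes sp2 in step 10). The step needs C5 and not C7 as Michael donor (only C5 closes a six-membered ring), the C7-to-C8 and not the C17-to-C6 aldol (C8 is the ester-activated, less hindered carbonyl and the acetoacetate enolises towards C9), and the C19/C20 cis relationship, which rests on the ester-axial preference and is the least secure of the three.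

Step 10
Reactants: 16 enone diester
Product: 19 lactone (ethyl 3α-acetoxy-19-oxo-6β,19-epoxy-12,13,14,15,16-pentanorlabd-8-en-11-oate), via β,γ-unsaturated ketone 17 (not isolated), via 6β-hydroxy diester 18 (not isolated)
Conditions: KN(SiMe3)2 (1.05 equiv), THF, −78 °C; AcOH, −78 °C; then CeCl3·7H2O, NaBH4, MeOH, −78 → 0 °C; aq. citric acid, rt
Reagents that add atoms: none
Why: Kinetic C7 protonation of the extended dienolate (deconjugation) should place the double bond at C8=C9, Luche reduction should deliver hydride to the α-face away from the axial C20 methyl and C19 ester to set the 6β-alcohol, and the syn-axial C19 ester should capture it as the γ-lactone.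

Step 11
Reactants: 19 lactone
Product: 20 12,13,14,15,16-pentanorlabd-8-ene-3α,6β,11,19-tetrol
Conditions: LiAlH4 (excess), THF, 0 °C → reflux; H2O
Reagents that add atoms: none
Why: LiAlH4 should reduce the lactone, the hindered conjugated ester (1,2-reduction) and the acetate in one operation without touching the tetrasubstituted alkene.

Step 12
Reactants: 20 12,13,14,15,16-pentanorlabd-8-ene-3α,6β,11,19-tetrol
Product: 21 11-bromo-12,13,14,15,16-pentanorlabd-8-ene-3α,6β,19-triol
Conditions: NBS, Me2S, CH2Cl2, −20 °C; then 20 in THF, −20 → 0 °C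
Reagents that add atoms: N-bromosuccinimide, O=C1CCC(=O)N1Br
Why: Corey–Kim halogenation is selective for allylic alcohols, bromide displacing only the allylic alkoxysulfonium ion while the neopentyl and the hindered secondary hydroxyls are returned on work-up.

Step 13
Reactants: 21 11-bromo-12,13,14,15,16-pentanorlabd-8-ene-3α,6β,19-triol; 22 tert-butyl acetoacetate
Product: 23 tert-butyl 3α,6β,19-trihydroxy-13-oxo-16-norlabd-8-en-15-oate
Conditions: 22 (5 equiv), NaH, THF, 0 °C; n-BuLi, 0 °C; then 21, 0 °C; H2O
Reagents that add atoms: none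
Why: Acetoacetate dianion γ-alkylation with the allylic bromide should form C11–C12, the excess dianion absorbing the three hydroxyl protons and being returned as 22 on work-up.

Step 14
Reactants: 23 tert-butyl 3α,6β,19-trihydroxy-13-oxo-16-norlabd-8-en-15-oate
Product: 24 tert-butyl (13Z)-13-(diethoxyphosphoryloxy)-3α,6β,19-trihydroxy-16-norlabda-8,13-dien-15-oate
Conditions: NaH (1.05 equiv), Et2O/THF, 0 °C; ClP(O)(OEt)2, 0 °C
Reagents that add atoms: diethyl chlorophosphate, CCOP(=O)(Cl)OCC
Why: O-phosphorylation of the chelated sodium enolate of the β-keto ester, far more acidic than the alcohols, should give the Z-enol phosphate.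

Step 15
Reactants: 24 tert-butyl (13Z)-13-(diethoxyphosphoryloxy)-3α,6β,19-trihydroxy-16-norlabda-8,13-dien-15-oate
Product: 25 tert-butyl (13E)-3α,6β,19-trihydroxylabda-8,13-dien-15-oate
Conditions: Me2CuLi (6 equiv), Et2O, −78 → −45 °C; H2O
Reagents that add atoms: lithium dimethylcuprate, [Li+].C[Cu-]C
Why: Cuprate addition–elimination on an enol phosphate proceeds with retention, so the Z-phosphate should give the (13E)-3-methyl enoate, the excess reagent covering the three hydroxyls.

Step 16
Reactants: 25 tert-butyl (13E)-3α,6β,19-trihydroxylabda-8,13-dien-15-oate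
Product: 26 tert-butyl (13E)-19-(tert-butyldimethylsilyloxy)-3α,6β-dihydroxylabda-8,13-dien-15-oate
Conditions: TBSCl (1.1 equiv), imidazole, DMF, 0 °C
Reagents that add atoms: tert-butyldimethylsilyl chloride, CC(C)(C)[Si](C)(C)Cl
Why: Silylation should be selective for the only primary hydroxyl (C19), the axial 3α- and 6β-hydroxyls being secondary and hindered.

Step 17
Reactants: 26 tert-butyl (13E)-19-(tert-butyldimethylsilyloxy)-3α,6β-dihydroxylabda-8,13-dien-15-oate; 27 isovaleryl chloride
Product: 28 tert-butyl (13E)-19-(tert-butyldimethylsilyloxy)-3α,6β-bis(3-methylbutanoyloxy)labda-8,13-dien-15-oate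
Conditions: 27 (6 equiv), pyridine, DMAP, CH2Cl2, 40 °C
Reagents that add atoms: none
Why: DMAP-catalysed acylation with excess acid chloride should esterify both hindered axial hydroxyls.

Step 18
Reactants: 28 tert-butyl (13E)-19-(tert-butyldimethylsilyloxy)-3α,6β-bis(3-methylbutanoyloxy)labda-8,13-dien-15-oate
Product: 29 (13E)-19-hydroxy-3α,6β-bis(3-methylbutanoyloxy)labda-8,13-dien-15-oic acid
Conditions: CF3CO2H/CH2Cl2 (1:4), H2O (trace), 0 °C → rt
Reagents that add atoms: none
Why: Acidolysis should cleave the tert-butyl ester through the tert-butyl cation and the primary silyl ether by protodesilylation while both isovalerates stay in place.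

**Compound list**

1 | methyl acetoacetate | COC(=O)CC(C)=O | starting material
2 | 3-bromo-1-(trimethylsilyl)prop-1-yne | C[Si](C)(C)C#CCBr | starting material
3 | methyl 3-oxo-7-(trimethylsilyl)hept-6-ynoate | COC(=O)CC(=O)CCC#C[Si](C)(C)C | intermediate
4 | methyl (3R)-3-hydroxy-7-(trimethylsilyl)hept-6-ynoate | C[Si](C)(C)C#CCC[C@@H](O)CC(=O)OC | intermediate
5 | methyl (2R,3R)-3-hydroxy-2-methyl-7-(trimethylsilyl)hept-6-ynoate | C[Si](C)(C)C#CCC[C@@H](O)[C@H](C(=O)OC)C | intermediate
6 | allyl bromide (3-bromoprop-1-ene) | C=CCBr | starting material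
7 | methyl (2R,3R)-3-hydroxy-2-methyl-2-(prop-2-en-1-yl)-7-(trimethylsilyl)hept-6-ynoate | C[Si](C)(C)C#CCC[C@@H](O)[C@](C)(C(=O)OC)CC=C | intermediate
8 | methyl (2R,3R)-3-hydroxy-2-methyl-2-(prop-2-en-1-yl)hept-6-ynoate | C#CCC[C@@H](O)[C@](C)(C(=O)OC)CC=C | intermediate
9 | methyl (2R,3R)-3-acetoxy-2-methyl-2-(prop-2-en-1-yl)hept-6-ynoate | C#CCC[C@@H](OC(C)=O)[C@](C)(C(=O)OC)CC=C | intermediate
10 | ethyl acetoacetate | CCOC(=O)CC(C)=O | starting material
11 | 1-ethyl 8-methyl (6R,7R)-6-acetoxy-2-acetyl-7-methyl-3-methylidene-7-(prop-2-en-1-yl)octanedioate (C2 epimers) | C=C(CC[C@@H](OC(C)=O)[C@](C)(C(=O)OC)CC=C)C(C(C)=O)C(=O)OCC | intermediate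
12 | 1-ethyl 8-methyl (6R,7R)-6-acetoxy-2-acetyl-7-methyl-3-methylidene-7-(2-oxopropyl)octanedioate (C2 epimers) | C=C(CC[C@@H](OC(C)=O)[C@](C)(C(=O)OC)CC(C)=O)C(C(C)=O)C(=O)OCC | intermediate
13 | alkylidene acetoacetate: 1-ethyl 8-methyl (6R,7R)-6-acetoxy-2-acetyl-3,7-dimethyl-7-(2-oxopropyl)oct-2-enedioate (E/Z mixture; not isolated) | CC(CC[C@@H](OC(C)=O)[C@](C)(C(=O)OC)CC(C)=O)=C(C(C)=O)C(=O)OCC | intermediate
14 | Michael adduct: ring A cyclohexane with 3α-OAc, C4 β-CO2CH3 and α-CH3, C5 α-H and acetyl (C6, C7), C10 β-CH3 and the CH(COCH3)CO2Et arm (C9 epimers; not isolated) | CC(=O)C(C(=O)OCC)[C@@]1(C)CC[C@@H](OC(C)=O)[C@](C)(C(=O)OC)[C@@H]1C(C)=O | intermediate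
15 | aldol: 11-ethyl 19-methyl 3α-acetoxy-8-hydroxy-6-oxo-12,13,14,15,16-pentanorlabdane-11,19-dioate (5α-H, 10β-CH3; C8 and C9 epimers; not isolated) | CC1(O)C(C(=O)OCC)[C@@]2(C)CC[C@@H](OC(C)=O)[C@](C)(C(=O)OC)[C@@H]2C(=O)C1 | intermediate
16 | enone diester: 11-ethyl 19-methyl 3α-acetoxy-6-oxo-12,13,14,15,16-pentanorlabd-7-ene-11,19-dioate (5α-H, 10β-CH3; C9 epimers) | O=C1C=C(C)C(C(=O)OCC)[C@@]2(C)CC[C@@H](OC(C)=O)[C@](C)(C(=O)OC)[C@H]12 | intermediate
17 | β,γ-unsaturated ketone: 11-ethyl 19-methyl 3α-acetoxy-6-oxo-12,13,14,15,16-pentanorlabd-8-ene-11,19-dioate (not isolated) | CC1=C(C(=O)OCC)[C@@]2(C)CC[C@@H](OC(C)=O)[C@](C)(C(=O)OC)[C@@H]2C(=O)C1 | intermediate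
18 | 6β-hydroxy diester: 11-ethyl 19-methyl 3α-acetoxy-6β-hydroxy-12,13,14,15,16-pentanorlabd-8-ene-11,19-dioate (not isolated) | CC1=C(C(=O)OCC)[C@@]2(C)CC[C@@H](OC(C)=O)[C@](C)(C(=O)OC)[C@@H]2[C@H](O)C1 | intermediate
19 | lactone: ethyl 3α-acetoxy-19-oxo-6β,19-epoxy-12,13,14,15,16-pentanorlabd-8-en-11-oate (19,6β-olide) | CC1=C(C(=O)OCC)[C@@]2(C)CC[C@@H](OC(C)=O)[C@](C)(C(=O)O3)[C@@H]2[C@H]3C1 | intermediate
20 | 12,13,14,15,16-pentanorlabd-8-ene-3α,6β,11,19-tetrol | CC1=C(CO)[C@@]2(C)CC[C@@H](O)[C@](C)(CO)[C@@H]2[C@H](O)C1 | intermediate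
21 | 11-bromo-12,13,14,15,16-pentanorlabd-8-ene-3α,6β,19-triol | CC1=C(CBr)[C@@]2(C)CC[C@@H](O)[C@](C)(CO)[C@@H]2[C@H](O)C1 | intermediate
22 | tert-butyl acetoacetate | CC(=O)CC(=O)OC(C)(C)C | starting material
23 | tert-butyl 3α,6β,19-trihydroxy-13-oxo-16-norlabd-8-en-15-oate | CC1=C(CCC(=O)CC(=O)OC(C)(C)C)[C@@]2(C)CC[C@@H](O)[C@](C)(CO)[C@@H]2[C@H](O)C1 | intermediate
24 | tert-butyl (13Z)-13-(diethoxyphosphoryloxy)-3α,6β,19-trihydroxy-16-norlabda-8,13-dien-15-oate | CC1=C(CC/C(OP(=O)(OCC)OCC)=C/C(=O)OC(C)(C)C)[C@@]2(C)CC[C@@H](O)[C@](C)(CO)[C@@H]2[C@H](O)C1 | intermediate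
25 | tert-butyl (13E)-3α,6β,19-trihydroxylabda-8,13-dien-15-oate | CC1=C(CC/C(C)=C/C(=O)OC(C)(C)C)[C@@]2(C)CC[C@@H](O)[C@](C)(CO)[C@@H]2[C@H](O)C1 | intermediate
26 | tert-butyl (13E)-19-(tert-butyldimethylsilyloxy)-3α,6β-dihydroxylabda-8,13-dien-15-oate | CC1=C(CC/C(C)=C/C(=O)OC(C)(C)C)[C@@]2(C)CC[C@@H](O)[C@](C)(CO[Si](C)(C)C(C)(C)C)[C@@H]2[C@H](O)C1 | intermediate
27 | isovaleryl chloride (3-methylbutanoyl chloride) | CC(C)CC(Cl)=O | starting material
28 | tert-butyl (13E)-19-(tert-butyldimethylsilyloxy)-3α,6β-bis(3-methylbutanoyloxy)labda-8,13-dien-15-oate | CC1=C(CC/C(C)=C/C(=O)OC(C)(C)C)[C@@]2(C)CC[C@@H](OC(=O)CC(C)C)[C@](C)(CO[Si](C)(C)C(C)(C)C)[C@@H]2[C@H](OC(=O)CC(C)C)C1 | intermediate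
29 | (13E)-19-hydroxy-3α,6β-bis(3-methylbutanoyloxy)labda-8,13-dien-15-oic acid; (3R,4S,5R,6R,10S) | CC1=C(CC/C(C)=C/C(=O)O)[C@@]2(C)CC[C@@H](OC(=O)CC(C)C)[C@](C)(CO)[C@@H]2[C@H](OC(=O)CC(C)C)C1 | target

**Step count and risks**

Total step count: 18. Longest linear sequence: 18 steps (1 to 29; compounds 2, 6, 10, 22 and 27 are purchased).

The three steps most likely to fail:

(a) The bicyclisation of step 9. The enol of the C6 ketone may add too slowly to the fully substituted carbon C10, so that intermolecular condensation of the ketone groups competes, and the facial selectivity at C10 relative to C4 may be low. The fallback sets out from 12 and splits the event into a Stork enamine Michael addition and a separate aldol condensation. Compound 12 is isomerised to 13 with catalytic Et3N and condensed with pyrrolidine (benzene, reflux, water separator) to the pyrrolidine enamine F1, whose more substituted regioisomer is the one that reacts on. Ring A closes to the cyclised enamine F2, which aqueous acetic acid hydrolyses to the Michael adduct 14, now isolated so that its C10 epimers can be separated by chromatography. TsOH in refluxing benzene then closes ring B, and the route is rejoined at 16.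

(b) The indium-catalysed alkenylation of step 7. The unsubstituted acetoacetate may be alkenylated twice, or the catalyst may be held by the acetate and ester groups so that the alkyne is not consumed. The fallback sets out from 9 and uses a halide and a cross-coupling. Haloboration of the terminal alkyne with B-iodo-9-borabicyclo[3.3.1]nonane gives the (Z)-2-iodoalkenylborane F3, and protonolysis with acetic acid gives the 2-iodoalkene F4. Copper-catalysed C-vinylation of ethyl acetoacetate 10 (CuI, L-proline, Cs2CO3, DMSO, 50 °C) then rejoins the route at 11.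

(c) The deconjugation and reduction of step 10. The β,γ-unsaturated ketone may return to conjugation before hydride arrives, followed by 1,4-reduction or formation of the wrong alkene isomer. The fallback sets out from 16 and reduces first. Luche reduction of the enone itself (NaBH4, CeCl3·7H2O, MeOH, −78 °C) gives the 6β-allylic alcohol F5, which lactonises to the Δ7 lactone F6. RhCl3·3H2O (cat.) in ethanol at 80 °C then moves the ring double bond into conjugation with the C11 ester by hydride addition and elimination, without a C9 carbanion that could expel the allylic lactone oxygen, and the route is rejoined at 19.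

**Further compounds**

F1 | step 9 | pyrrolidine enamine of 13 at the C6 ketone (C5=C6 regioisomer) | CC(CC[C@@H](OC(C)=O)[C@](C)(C(=O)OC)C=C(C)N1CCCC1)=C(C(C)=O)C(=O)OCC
F2 | step 9 | cyclised enamine: ring A closed, C6 as its pyrrolidine enamine (C9 epimers) | CC(=O)C(C(=O)OCC)[C@@]1(C)CC[C@@H](OC(C)=O)[C@](C)(C(=O)OC)[C@@H]1C(=C)N1CCCC1
F3 | step 7 | (Z)-2-iodoalkenylborane from 9 and B-iodo-9-borabicyclo[3.3.1]nonane | I/C(CC[C@@H](OC(C)=O)[C@](C)(C(=O)OC)CC=C)=C\B1C2CCCC1CCC2
F4 | step 7 | methyl (2R,3R)-3-acetoxy-6-iodo-2-methyl-2-(prop-2-en-1-yl)hept-6-enoate | C=C(I)CC[C@@H](OC(C)=O)[C@](C)(C(=O)OC)CC=C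
F5 | step 10 | 11-ethyl 19-methyl 3α-acetoxy-6β-hydroxy-12,13,14,15,16-pentanorlabd-7-ene-11,19-dioate (C9 epimers) | C1=C(C)C(C(=O)OCC)[C@@]2(C)CC[C@@H](OC(C)=O)[C@](C)(C(=O)OC)[C@@H]2[C@@H]1O
F6 | step 10 | ethyl 3α-acetoxy-19-oxo-6β,19-epoxy-12,13,14,15,16-pentanorlabd-7-en-11-oate (C9 epimers) | C1=C(C)C(C(=O)OCC)[C@@]2(C)CC[C@@H](OC(C)=O)[C@](C)(C(=O)O3)[C@@H]2[C@@H]13
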